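**Retrosynthetic overview**

1. Target 24 comes from its tert-butyl ester 23; the (E)-enol ester is made by a stereoretentive copper-catalysed C–O coupling of an (E)-alkenylboron (21/22), itself from C4-aldehyde 20. The aldehyde and the 2-oxopropyl group come from ozonolysis of the propenyl and methallyl groups of 19.
2. Cycloheptenone ester 19 comes from trans-hydrindanone 16 by a one-carbon ring expansion (diazoacetate inserts C7 with its carboxyl between C6 and C8), then selenoxide dehydrogenation. The C4 and C5 side chains come from enone 13 by dissolving-metal reductive alkylation, which also removes the sulfone.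
3. Key disconnection: the C1–C2 and C3–C3a bonds of the cyclopentane. Phenyl vinyl sulfone (C2–C3) is stitched between the α'-enolate carbon (C3a) and the epoxide carbon (C1) of monocyclic epoxy-enone 7 in one anionic [3+2] annulation (Michael addition, then 5-exo epoxide opening).
4. Enabling feature: the unsubstituted C2–C3 bridge of the cyclopentane lies between quaternary C3a, which is α to C4 (a ketone carbonyl in 7, so C3a is an enolate carbon), and C1, whose neighbouring exocyclic C(CH3)2–OH oxygen marks C1 as a former epoxide carbon.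
5. Epoxy-enone 7 comes from (R)-carvone (Criegee degradation, cuprate addition/elimination that relays the stereocentre to C8a, Shi epoxidation). Ring order: six-membered ring (from carvone), then cyclopentane (key step), then seven-membered ring (ring expansion).

Key step: step 4

Remark on the chemistry: locants in the overview and in the Why lines are those of the target (octahydroazulene: C1 carbinol-bearing CH, C2–C3 the CH2CH2 bridge, C3a quaternary, C4 and C5 side-chain carbons, C6 ketone, C7 carboxyl-bearing carbon, C8 vinylic CH, C8a ring-fusion CH). Centres that are erased later (the methyl-bearing carbon of 5, the sulfonyl carbon of 9–13, the carbinol carbon of 12, C7 of 17 and 18) are left undefined in the SMILES; 6 and 7 are drawn as the trans epimers.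

**Route**

Step 1
Reactants: 1 (R)-(−)-carvone
Product: 4 (1R)-4-methyl-5-oxocyclohex-3-en-1-yl acetate, via methoxy hydroperoxide 2 (not isolated), via peroxyacetate 3 (not isolated)
Conditions: O3, CH2Cl2/MeOH, −78 °C; then Ac2O, Et3N, DMAP (cat.), 0 → 40 °C
Reagents that add atoms: ozone, [O-][O+]=O; methanol, CO
Why: Ozone cleaves the electron-rich isopropenyl group in preference to the enone, and the α-methoxy hydroperoxide is acylated and undergoes Criegee rearrangement with retention at the migrating ring carbon (acetate then demethylates the dioxacarbenium ion), so the carvone stereocentre is carried into the acetate unchanged.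

Step 2
Reactants: 4 (1R)-4-methyl-5-oxocyclohex-3-en-1-yl acetate
Product: 6 (5S,6S)-6-methyl-5-(2-methylprop-1-en-1-yl)cyclohex-2-en-1-one, via acetoxy ketone 5 (not isolated)
Conditions: (CH3)2C=CHMgBr (2.2 equiv), CuBr·SMe2 (1.1 equiv), THF, −78 → −40 °C; NH4Cl; then DBU, CH2Cl2, rt
Reagents that add atoms: 2-methylprop-1-enylmagnesium bromide, CC(C)=C[Mg]Br
Why: Cuprate conjugate addition should occur anti to the acetoxy group (trans-3,5) and so sets the future C8a centre, and E1cB elimination of acetate with DBU then moves the enone and erases the carvone-derived centre (traceless chirality relay).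

Step 3
Reactants: 6 (5S,6S)-6-methyl-5-(2-methylprop-1-en-1-yl)cyclohex-2-en-1-one
Product: 7 (5R,6S)-5-[(2R)-3,3-dimethyloxiran-2-yl]-6-methylcyclohex-2-en-1-one
Conditions: Shi ketone (D-fructose-derived, 30 mol %), Oxone (2KHSO5·KHSO4·K2SO4), K2CO3, Bu4NHSO4, MeCN/dimethoxymethane/aq. buffer pH 10.5, 0 °C
Reagents that add atoms: potassium peroxymonosulfate (active part of Oxone), [K+].[O-]S(=O)(=O)OO
Why: Shi epoxidation: the chiral dioxirane reacts only with the electron-rich trisubstituted alkene (the enone is inert) and its spiro transition state should deliver the (R)-epoxide under catalyst control.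

Step 4
Reactants: 7 (5R,6S)-5-[(2R)-3,3-dimethyloxiran-2-yl]-6-methylcyclohex-2-en-1-one
Product: 11 (1S,3aS,7aS)-1-(2-hydroxypropan-2-yl)-3a-methyl-2-(phenylsulfonyl)-1,2,3,3a,7,7a-hexahydro-4H-inden-4-one, via lithium enolate 8 (not isolated), via dilithio dianion 9 (not isolated), via deconjugated enone 10 (not isolated)
Conditions: LiN(iPr)2 (1.05 equiv), THF, −78 °C; CH2=CHSO2Ph (1.0 equiv), −78 °C; LiN(iPr)2 (1.1 equiv), HMPA, −78 → 0 °C; MeOH, then DBU (cat.), CH2Cl2, rt
Reagents that add atoms: phenyl vinyl sulfone, C=CS(=O)(=O)c1ccccc1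
Why: Kinetic α'-deprotonation gives cross-conjugated enolate 8, whose Michael addition to phenyl vinyl sulfone forms the C3–C3a bond and an α-sulfonyl carbanion; the second equivalent of base keeps this carbanion alive and parks the enone as its dienolate (dianion 9), and on warming the carbanion opens the epoxide at its secondary carbon to form the C1–C2 bond and unveil the tertiary alkoxide. The closest known reaction types are the Michael-initiated ring closure of cyclohexenone α'-enolates with vinyl sulfones (bicycloannulation) and the cyclization of epoxides by nitrile- or sulfone-stabilized carbanions (Stork epoxynitrile cyclization). The cyclopentane closes in the 5-exo-tet mode at the less hindered epoxide carbon, 6-endo attack at the fully substituted carbon being disfavoured. C3a is controlled by the existing C8a centre, because allylic 1,2-strain holds the epoxide-bearing side chain pseudo-axial on the enolate and the acceptor adds to the opposite face, which makes the ring fusion trans and leaves the methyl group cis to the C1 side chain; C1 is set by SN2 inversion of the (R)-epoxide, and the sulfonyl-bearing C2 is uncontrolled but is reduced to CH2 in step 7. The step needs the Michael addition to outrun 3-exo opening of the epoxide by the enolate (the mixture is held at −78 °C until the enolate is consumed) and the epoxide opening to outrun intramolecular Michael addition of the carbanion to the enone, which is secured by the dienolate form of the ketone and by the equatorial position of the sulfonylethyl chain; kinetic protonation of the dienolate gives some deconjugated enone 10, which DBU returns to 11.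

Step 5
Reactants: 11 (1S,3aS,7aS)-1-(2-hydroxypropan-2-yl)-3a-methyl-2-(phenylsulfonyl)-1,2,3,3a,7,7a-hexahydro-4H-inden-4-one
Product: 12 (1S,3aS,7aS)-1-(2-hydroxypropan-2-yl)-3a-methyl-2-(phenylsulfonyl)-4-(prop-2-en-1-yl)-2,3,3a,4,7,7a-hexahydro-1H-inden-4-ol
Conditions: CH2=CHCH2MgBr (4 equiv), THF, −78 → 0 °C
Reagents that add atoms: allylmagnesium bromide, C=CC[Mg]Br
Why: Grignard 1,2-addition of the allyl reagent to the hindered enone carbonyl through a cyclic transition state; the new carbinol centre is destroyed in step 6, and the excess reagent covers the free hydroxyl group.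

Step 6
Reactants: 12 (1S,3aS,7aS)-1-(2-hydroxypropan-2-yl)-3a-methyl-2-(phenylsulfonyl)-4-(prop-2-en-1-yl)-2,3,3a,4,7,7a-hexahydro-1H-inden-4-ol
Product: 13 (1S,3aS,7aS)-1-(2-hydroxypropan-2-yl)-3a-methyl-2-(phenylsulfonyl)-4-(prop-2-en-1-yl)-1,2,3,3a,7,7a-hexahydro-6H-inden-6-one
Conditions: pyridinium chlorochromate (C5H5NH[CrO3Cl]), NaOAc, 4 Å MS, CH2Cl2, rt
Reagents that add atoms: none
Why: Dauben–Babler oxidative 1,3-transposition: the chromate ester of the tertiary allylic alcohol undergoes [3,3] shift and oxidation, which moves the oxygen to C6 and gives the β-allyl enone, while the other tertiary alcohol cannot be oxidized.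

Step 7
Reactants: 13 (1S,3aS,7aS)-1-(2-hydroxypropan-2-yl)-3a-methyl-2-(phenylsulfonyl)-4-(prop-2-en-1-yl)-1,2,3,3a,7,7a-hexahydro-6H-inden-6-one
Product: 15 (1S,3aS,4S,5S,7aS)-1-(2-hydroxypropan-2-yl)-3a-methyl-5-(2-methylprop-2-en-1-yl)-4-(prop-2-en-1-yl)octahydro-6H-inden-6-one, via lithium enolate 14 (not isolated)
Conditions: Li (5 equiv), NH3/THF, −78 °C; isoprene; CH2=C(CH3)CH2Br, −78 → −33 °C; NH4Cl
Reagents that add atoms: 3-bromo-2-methylprop-1-ene, CC(=C)CBr
Why: Stork-type dissolving-metal reductive alkylation with concurrent reductive desulfonylation: axial protonation of the β-carbanion should put the C4 allyl group equatorial (cis to the axial angular methyl), the regiodefined enolate 14 is alkylated at C5 anti to the C4 substituent and to the angular methyl (trans, equatorial, also the thermodynamic epimer), and the same electrons cleave the C–SO2Ph bond.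

Step 8
Reactants: 15 (1S,3aS,4S,5S,7aS)-1-(2-hydroxypropan-2-yl)-3a-methyl-5-(2-methylprop-2-en-1-yl)-4-(prop-2-en-1-yl)octahydro-6H-inden-6-one
Product: 16 (1S,3aS,4S,5S,7aS)-1-(2-hydroxypropan-2-yl)-3a-methyl-5-(2-methylprop-2-en-1-yl)-4-[(1E)-prop-1-en-1-yl]octahydro-6H-inden-6-one
Conditions: [Ir(cod)(PMePh2)2]PF6 (2 mol %, activated with H2), THF, rt
Reagents that add atoms: none
Why: Iridium hydride-catalysed alkene isomerization should move the monosubstituted allyl double bond by one position to the (E)-propenyl group, while the 1,1-disubstituted methallyl alkene inserts too slowly to react.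

Step 9
Reactants: 16 (1S,3aS,4S,5S,7aS)-1-(2-hydroxypropan-2-yl)-3a-methyl-5-(2-methylprop-2-en-1-yl)-4-[(1E)-prop-1-en-1-yl]octahydro-6H-inden-6-one
Product: 17 tert-butyl (1S,3aS,4S,5S,8aS)-1-(2-hydroxypropan-2-yl)-3a-methyl-5-(2-methylprop-2-en-1-yl)-6-oxo-4-[(1E)-prop-1-en-1-yl]decahydroazulene-7-carboxylate
Conditions: tert-butyl diazoacetate, BF3·OEt2, CH2Cl2, −78 → −20 °C
Reagents that add atoms: tert-butyl diazoacetate, CC(C)(C)OC(=O)C=[N+]=[N-]
Why: Lewis acid-promoted diazoacetate homologation of the ketone (Tiffeneau–Demjanov-type ring expansion) inserts C7 together with its carboxyl group, and the less substituted C8 methylene should migrate in preference to the branched C5, so the ester ends up between C6 and C8.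

Step 10
Reactants: 17 tert-butyl (1S,3aS,4S,5S,8aS)-1-(2-hydroxypropan-2-yl)-3a-methyl-5-(2-methylprop-2-en-1-yl)-6-oxo-4-[(1E)-prop-1-en-1-yl]decahydroazulene-7-carboxylate
Product: 19 tert-butyl (1S,3aS,4S,5S,8aS)-1-(2-hydroxypropan-2-yl)-3a-methyl-5-(2-methylprop-2-en-1-yl)-6-oxo-4-[(1E)-prop-1-en-1-yl]-1,2,3,3a,4,5,6,8a-octahydroazulene-7-carboxylate, via selenide 18 (not isolated)
Conditions: NaH (2.2 equiv), THF, 0 °C; PhSeBr, −78 °C; then 30% H2O2, CH2Cl2, 0 °C
Reagents that add atoms: none
Why: Selenenylation of the β-keto ester enolate (much faster than addition of PhSeBr to the alkenes at −78 °C) followed by selenoxide syn-elimination, which can only take a hydrogen from C8, gives the C7=C8 enone ester without touching C8a.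

Step 11
Reactants: 19 tert-butyl (1S,3aS,4S,5S,8aS)-1-(2-hydroxypropan-2-yl)-3a-methyl-5-(2-methylprop-2-en-1-yl)-6-oxo-4-[(1E)-prop-1-en-1-yl]-1,2,3,3a,4,5,6,8a-octahydroazulene-7-carboxylate
Product: 20 tert-butyl (1S,3aS,4S,5S,8aS)-4-formyl-1-(2-hydroxypropan-2-yl)-3a-methyl-6-oxo-5-(2-oxopropyl)-1,2,3,3a,4,5,6,8a-octahydroazulene-7-carboxylate
Conditions: O3, CH2Cl2/MeOH, pyridine, −78 °C (indicator end point); Me2S
Reagents that add atoms: ozone, [O-][O+]=O
Why: Ozonolysis cleaves the two electron-rich alkenes (propenyl to the C4 formyl group, methallyl to the 2-oxopropyl group) and spares the doubly acceptor-substituted C7=C8 bond; the formyl group stays in the equatorial, thermodynamically preferred position, and the keto aldehyde is used at once to avoid aldol closure.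

Step 12
Reactants: 20 tert-butyl (1S,3aS,4S,5S,8aS)-4-formyl-1-(2-hydroxypropan-2-yl)-3a-methyl-6-oxo-5-(2-oxopropyl)-1,2,3,3a,4,5,6,8a-octahydroazulene-7-carboxylate
Product: 21 tert-butyl (1S,3aS,4S,5S,8aS)-1-(2-hydroxypropan-2-yl)-3a-methyl-6-oxo-5-(2-oxopropyl)-4-[(E)-2-(4,4,5,5-tetramethyl-1,3,2-dioxaborolan-2-yl)ethenyl]-1,2,3,3a,4,5,6,8a-octahydroazulene-7-carboxylate
Conditions: CrCl2 (8 equiv), LiI, Cl2CHB(pin), THF, rt
Reagents that add atoms: 2-(dichloromethyl)-4,4,5,5-tetramethyl-1,3,2-dioxaborolane, ClC(Cl)B1OC(C)(C)C(C)(C)O1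
Why: Takai–Utimoto borylolefination: the gem-dichromium reagent adds to the aldehyde only (ketones and the enone ester are left) and the elimination should give the (E)-alkenylboronate.

Step 13
Reactants: 21 tert-butyl (1S,3aS,4S,5S,8aS)-1-(2-hydroxypropan-2-yl)-3a-methyl-6-oxo-5-(2-oxopropyl)-4-[(E)-2-(4,4,5,5-tetramethyl-1,3,2-dioxaborolan-2-yl)ethenyl]-1,2,3,3a,4,5,6,8a-octahydroazulene-7-carboxylate
Product: 23 tert-butyl (1S,3aS,4S,5S,8aS)-1-(2-hydroxypropan-2-yl)-3a-methyl-4-[(E)-2-(3-methylbut-2-enoyloxy)ethenyl]-6-oxo-5-(2-oxopropyl)-1,2,3,3a,4,5,6,8a-octahydroazulene-7-carboxylate, via trifluoroborate 22 (not isolated)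
Conditions: KHF2, MeOH/H2O, rt; then 3-methylbut-2-enoic acid, CuBr (10 mol %), DMAP (20 mol %), 4 Å MS, O2, MeCN, 40 °C
Reagents that add atoms: 3-methylbut-2-enoic acid, CC(C)=CC(=O)O
Why: Chan–Lam-type copper-catalysed oxidative C–O coupling of the alkenyltrifluoroborate with the carboxylic acid should proceed with retention of alkene geometry, so the (E)-enol ester follows from the (E)-alkenylboron, and the acid-buffered medium is too weakly basic to deconjugate the enone ester.

Step 14
Reactants: 23 tert-butyl (1S,3aS,4S,5S,8aS)-1-(2-hydroxypropan-2-yl)-3a-methyl-4-[(E)-2-(3-methylbut-2-enoyloxy)ethenyl]-6-oxo-5-(2-oxopropyl)-1,2,3,3a,4,5,6,8a-octahydroazulene-7-carboxylate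
Product: 24 (1S,3aS,4S,5S,8aS)-1-(2-hydroxypropan-2-yl)-3a-methyl-4-[(E)-2-(3-methylbut-2-enoyloxy)ethenyl]-6-oxo-5-(2-oxopropyl)-1,2,3,3a,4,5,6,8a-octahydroazulene-7-carboxylic acid
Conditions: ZnBr2 (5 equiv), CH2Cl2, rt
Reagents that add atoms: none
Why: Chelation-assisted Lewis-acid cleavage of the tert-butyl ester (loss of 2-methylpropene) should free the acid without base or strong protic acid, so the enol ester, the tertiary alcohol and the C8a–H next to the enone are left alone.

**Compound list**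

1 | (R)-(−)-carvone, (5R)-2-methyl-5-(prop-1-en-2-yl)cyclohex-2-en-1-one | CC1=CC[C@@H](C(C)=C)CC1=O | starting material
2 | (5R)-5-(1-hydroperoxy-1-methoxyethyl)-2-methylcyclohex-2-en-1-one | CC1=CC[C@@H](C(C)(OC)OO)CC1=O | intermediate
3 | 1-methoxy-1-[(1R)-4-methyl-5-oxocyclohex-3-en-1-yl]ethyl ethaneperoxoate | CC1=CC[C@@H](C(C)(OC)OOC(C)=O)CC1=O | intermediate
4 | (1R)-4-methyl-5-oxocyclohex-3-en-1-yl acetate | CC1=CC[C@@H](OC(C)=O)CC1=O | intermediate
5 | (1R,3S)-4-methyl-3-(2-methylprop-1-en-1-yl)-5-oxocyclohexyl acetate (3,5-trans; C4 epimers) | CC1C(=O)C[C@H](OC(C)=O)C[C@H]1C=C(C)C | intermediate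
6 | (5S,6S)-6-methyl-5-(2-methylprop-1-en-1-yl)cyclohex-2-en-1-one | O=C1C=CC[C@@H](C=C(C)C)[C@@H]1C | intermediate
7 | (5R,6S)-5-[(2R)-3,3-dimethyloxiran-2-yl]-6-methylcyclohex-2-en-1-one | O=C1C=CC[C@@H]([C@H]2OC2(C)C)[C@@H]1C | intermediate
8 | lithium (3R)-3-[(2R)-3,3-dimethyloxiran-2-yl]-2-methylcyclohexa-1,5-dien-1-olate (α'-enolate of 7) | [Li+].[O-]C1=C(C)[C@H]([C@H]2OC2(C)C)CC=C1 | intermediate
9 | dilithio dianion (dienolate and α-sulfonyl carbanion) of the Michael adduct of 8 and phenyl vinyl sulfone | [Li+].[Li+].[O-]C1=CC=C[C@@H]([C@H]2OC2(C)C)[C@]1(C)C[CH-]S(=O)(=O)c1ccccc1 | intermediate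
10 | (1S,3aS,7aS)-1-(2-hydroxypropan-2-yl)-3a-methyl-2-(phenylsulfonyl)-1,2,3,3a,5,7a-hexahydro-4H-inden-4-one (β,γ-enone isomer of 11) | O=C1CC=C[C@H]2[C@@H](C(C)(C)O)C(S(=O)(=O)c3ccccc3)C[C@]12C | intermediate
11 | (1S,3aS,7aS)-1-(2-hydroxypropan-2-yl)-3a-methyl-2-(phenylsulfonyl)-1,2,3,3a,7,7a-hexahydro-4H-inden-4-one (trans-fused; C2 epimers) | O=C1C=CC[C@H]2[C@@H](C(C)(C)O)C(S(=O)(=O)c3ccccc3)C[C@]12C | intermediate
12 | (1S,3aS,7aS)-1-(2-hydroxypropan-2-yl)-3a-methyl-2-(phenylsulfonyl)-4-(prop-2-en-1-yl)-2,3,3a,4,7,7a-hexahydro-1H-inden-4-ol (C2 and C4 epimers) | C=CCC1(O)C=CC[C@H]2[C@@H](C(C)(C)O)C(S(=O)(=O)c3ccccc3)C[C@]12C | intermediate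
13 | (1S,3aS,7aS)-1-(2-hydroxypropan-2-yl)-3a-methyl-2-(phenylsulfonyl)-4-(prop-2-en-1-yl)-1,2,3,3a,7,7a-hexahydro-6H-inden-6-one | O=C1C[C@H]2[C@@H](C(C)(C)O)C(S(=O)(=O)c3ccccc3)C[C@]2(C)C(CC=C)=C1 | intermediate
14 | dilithium salt (C5=C6 enolate and tertiary alkoxide) of (1S,3aR,4S,7aS)-1-(2-hydroxypropan-2-yl)-3a-methyl-4-(prop-2-en-1-yl)octahydro-6H-inden-6-one | [Li+].[Li+].C1=C([O-])C[C@H]2[C@@H](C(C)(C)[O-])CC[C@]2(C)[C@H]1CC=C | intermediate
15 | (1S,3aS,4S,5S,7aS)-1-(2-hydroxypropan-2-yl)-3a-methyl-5-(2-methylprop-2-en-1-yl)-4-(prop-2-en-1-yl)octahydro-6H-inden-6-one | CC(=C)C[C@@H]1C(=O)C[C@H]2[C@@H](C(C)(C)O)CC[C@]2(C)[C@H]1CC=C | intermediate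
16 | (1S,3aS,4S,5S,7aS)-1-(2-hydroxypropan-2-yl)-3a-methyl-5-(2-methylprop-2-en-1-yl)-4-[(1E)-prop-1-en-1-yl]octahydro-6H-inden-6-one | CC(=C)C[C@@H]1C(=O)C[C@H]2[C@@H](C(C)(C)O)CC[C@]2(C)[C@H]1/C=C/C | intermediate
17 | tert-butyl (1S,3aS,4S,5S,8aS)-1-(2-hydroxypropan-2-yl)-3a-methyl-5-(2-methylprop-2-en-1-yl)-6-oxo-4-[(1E)-prop-1-en-1-yl]decahydroazulene-7-carboxylate (C7 epimers) | CC(=C)C[C@@H]1C(=O)C(C(=O)OC(C)(C)C)C[C@H]2[C@@H](C(C)(C)O)CC[C@]2(C)[C@H]1/C=C/C | intermediate
18 | tert-butyl (1S,3aS,4S,5S,8aS)-1-(2-hydroxypropan-2-yl)-3a-methyl-5-(2-methylprop-2-en-1-yl)-6-oxo-7-(phenylselanyl)-4-[(1E)-prop-1-en-1-yl]decahydroazulene-7-carboxylate | CC(=C)C[C@@H]1C(=O)C([Se]c3ccccc3)(C(=O)OC(C)(C)C)C[C@H]2[C@@H](C(C)(C)O)CC[C@]2(C)[C@H]1/C=C/C | intermediate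
19 | tert-butyl (1S,3aS,4S,5S,8aS)-1-(2-hydroxypropan-2-yl)-3a-methyl-5-(2-methylprop-2-en-1-yl)-6-oxo-4-[(1E)-prop-1-en-1-yl]-1,2,3,3a,4,5,6,8a-octahydroazulene-7-carboxylate | CC(=C)C[C@@H]1C(=O)C(C(=O)OC(C)(C)C)=C[C@H]2[C@@H](C(C)(C)O)CC[C@]2(C)[C@H]1/C=C/C | intermediate
20 | tert-butyl (1S,3aS,4S,5S,8aS)-4-formyl-1-(2-hydroxypropan-2-yl)-3a-methyl-6-oxo-5-(2-oxopropyl)-1,2,3,3a,4,5,6,8a-octahydroazulene-7-carboxylate | CC(=O)C[C@@H]1C(=O)C(C(=O)OC(C)(C)C)=C[C@H]2[C@@H](C(C)(C)O)CC[C@]2(C)[C@H]1C=O | intermediate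
21 | tert-butyl (1S,3aS,4S,5S,8aS)-1-(2-hydroxypropan-2-yl)-3a-methyl-6-oxo-5-(2-oxopropyl)-4-[(E)-2-(4,4,5,5-tetramethyl-1,3,2-dioxaborolan-2-yl)ethenyl]-1,2,3,3a,4,5,6,8a-octahydroazulene-7-carboxylate | CC(=O)C[C@@H]1C(=O)C(C(=O)OC(C)(C)C)=C[C@H]2[C@@H](C(C)(C)O)CC[C@]2(C)[C@H]1/C=C/B1OC(C)(C)C(C)(C)O1 | intermediate
22 | potassium trifluoro[(E)-2-(azulen-4-yl)ethenyl]borate corresponding to 21 (Bpin replaced by BF3K) | [K+].CC(=O)C[C@@H]1C(=O)C(C(=O)OC(C)(C)C)=C[C@H]2[C@@H](C(C)(C)O)CC[C@]2(C)[C@H]1/C=C/[B-](F)(F)F | intermediate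
23 | tert-butyl (1S,3aS,4S,5S,8aS)-1-(2-hydroxypropan-2-yl)-3a-methyl-4-[(E)-2-(3-methylbut-2-enoyloxy)ethenyl]-6-oxo-5-(2-oxopropyl)-1,2,3,3a,4,5,6,8a-octahydroazulene-7-carboxylate | CC(=O)C[C@@H]1C(=O)C(C(=O)OC(C)(C)C)=C[C@H]2[C@@H](C(C)(C)O)CC[C@]2(C)[C@H]1/C=C/OC(=O)C=C(C)C | intermediate
24 | (1S,3aS,4S,5S,8aS)-1-(2-hydroxypropan-2-yl)-3a-methyl-4-[(E)-2-(3-methylbut-2-enoyloxy)ethenyl]-6-oxo-5-(2-oxopropyl)-1,2,3,3a,4,5,6,8a-octahydroazulene-7-carboxylic acid (CNP0290717.1) | CC(=O)C[C@@H]1C(=O)C(C(=O)O)=C[C@H]2[C@@H](C(C)(C)O)CC[C@]2(C)[C@H]1/C=C/OC(=O)C=C(C)C | target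

**Step count and risks**

Total steps: 14. Longest linear sequence: 14 steps, all linear from (R)-carvone 1.

The three steps most likely to fail, with fallbacks:

Step 4 (key step). The hindered tetrasubstituted enolate may add to the vinyl sulfone too slowly. In that case the enolate can open the epoxide in a 3-exo fashion (cyclopropane formation), or the vinyl sulfone can polymerize anionically. After the addition, intramolecular Michael addition of the carbanion to the enone or proton transfer can compete with the 5-exo epoxide opening. The fallback makes the two bonds in separate, individually known operations, starting from 6, which carries no epoxide, so the Michael addition can be pushed (HMPA, −78 to −40 °C) and quenched cold with acetic acid. This gives the keto sulfone (5S,6S)-6-methyl-5-(2-methylprop-1-en-1-yl)-6-[2-(phenylsulfonyl)ethyl]cyclohex-2-en-1-one F1. Shi epoxidation of F1 gives the epoxy sulfone (5R,6S)-5-[(2R)-3,3-dimethyloxiran-2-yl]-6-methyl-6-[2-(phenylsulfonyl)ethyl]cyclohex-2-en-1-one F2. Closing F2 with LiN(iPr)2 (2.2 equiv) in THF/HMPA (sulfone-carbanion epoxide cyclization) rejoins the route at 11.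

Step 7. Three events share one flask. The lithium amide formed during C–S cleavage can scramble the enolate by proton exchange, which would cause alkylation at C7 or double alkylation. The ketone may also be over-reduced, or the tertiary alkoxide O-alkylated. The fallback separates reduction and alkylation, starting from 13: Li/NH3 reduction is quenched with Me3SiCl/Et3N to isolate the bis-silylated enol ether, the trimethylsilyl enol ether of the C6 ketone with a trimethylsilyl ether at the tertiary alcohol F3. The amide-free lithium enolate is then regenerated from F3 with MeLi in THF and alkylated with 3-bromo-2-methylprop-1-ene. Dilute acid on work-up removes the tertiary silyl ether and rejoins the route at 15.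

Step 13. Protodeboronation or oxidative homocoupling of the alkenylborate may outpace C–O bond formation, and the amine base may slowly deconjugate the enone ester through deprotonation at C8a. The fallback changes the bond construction, starting from 21: oxidation with NaBO3·4H2O in THF/H2O gives the aldehyde tert-butyl (1S,3aR,4S,5S,8aS)-1-(2-hydroxypropan-2-yl)-3a-methyl-6-oxo-4-(2-oxoethyl)-5-(2-oxopropyl)-1,2,3,3a,4,5,6,8a-octahydroazulene-7-carboxylate F4. O-acylation of the aldehyde enol of F4 with 3-methylbut-2-enoic anhydride, Et3N and DMAP (cat.) in CH2Cl2 at 0 °C gives the enol ester. This is expected to form as an E/Z mixture, so the (E)-isomer must be separated by chromatography; it rejoins the route at 23.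

**Further compounds**

F1 | step 4 | (5S,6S)-6-methyl-5-(2-methylprop-1-en-1-yl)-6-[2-(phenylsulfonyl)ethyl]cyclohex-2-en-1-one | O=C1C=CC[C@@H](C=C(C)C)[C@]1(C)CCS(=O)(=O)c1ccccc1
F2 | step 4 | (5R,6S)-5-[(2R)-3,3-dimethyloxiran-2-yl]-6-methyl-6-[2-(phenylsulfonyl)ethyl]cyclohex-2-en-1-one | O=C1C=CC[C@@H]([C@H]2OC2(C)C)[C@]1(C)CCS(=O)(=O)c1ccccc1
F3 | step 7 | trimethylsilyl enol ether (C5=C6) of (1S,3aR,4S,7aS)-3a-methyl-4-(prop-2-en-1-yl)-1-[2-(trimethylsilyloxy)propan-2-yl]octahydro-6H-inden-6-one | C1=C(O[Si](C)(C)C)C[C@H]2[C@@H](C(C)(C)O[Si](C)(C)C)CC[C@]2(C)[C@H]1CC=C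
F4 | step 13 | tert-butyl (1S,3aR,4S,5S,8aS)-1-(2-hydroxypropan-2-yl)-3a-methyl-6-oxo-4-(2-oxoethyl)-5-(2-oxopropyl)-1,2,3,3a,4,5,6,8a-octahydroazulene-7-carboxylate | CC(=O)C[C@@H]1C(=O)C(C(=O)OC(C)(C)C)=C[C@H]2[C@@H](C(C)(C)O)CC[C@]2(C)[C@H]1CC=O
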